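**Retrosynthetic overview**

1. Feature: the tetrasubstituted exocyclic alkene C9=C11 (C11 bears Cl and aryl carbon C1′) sits on ring B carbon C9 between quaternary C10 and C8(H)Me. It is read as the untouched π bond of a 1-aryl-1-chloroallene C10=C9=C11.
2. Key disconnection: retro-[4+2] across C5–C10 and C8–C9 opens ring B (the cycloaddition ring) and ring A (the ring of the C1–C4 tether) together, back to an acyclic (5E,7E)-dienyl (aR)-chloroallene. No ring is made earlier.
3. The chloroallene comes from the (S)-tertiary aryl propargylic alcohol by anti-SN2′ chlorination. The aryl–C11 bond comes from Sonogashira coupling with the diacetate of 2-iodo-6-methoxyhydroquinone (Dakin oxidation of 5-iodovanillin).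
4. The (S)-carbinol C10 comes from Sharpless epoxidation of an (E)-allylic alcohol followed by epoxy chloride fragmentation. The chain comes from isobutyronitrile alkylation (C3–C4), Takai/Suzuki diene construction (C5–C8) and alkyne carboalumination (C10 methyl, C11).
5. After the cycloaddition: diimide reduction of C6=C7, then acetate methanolysis.

Key step: step 13

Remark: locants C1–C11 are those of the decalin skeleton (C4 = CMe2, C5/C10 ring fusion, C8 = CHMe, C11 = exocyclic CCl(aryl)). The aryl iodide from 5-iodovanillin is used instead of the bromide so that the coupling can run at room temperature with the aryl acetates in place. The asymmetric ketone ethynylation is replaced by an epoxidation/fragmentation sequence, because a methyl n-alkyl ketone gives poor facial discrimination.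

**Route**

Step 1
Reactants: 1 isobutyronitrile; 2 (5-chloropent-1-yn-1-yl)trimethylsilane
Product: 4 2,2-dimethyl-7-(trimethylsilyl)hept-6-ynenitrile, via lithiated isobutyronitrile 3 (not isolated)
Conditions: LDA, THF, −78 °C; then 2, DMPU, −78 °C to rt
Reagents that add atoms: none
Why: SN2 alkylation of a tertiary nitrile anion by a primary alkyl chloride builds quaternary C4 and the C3–C4 bond, the silyl cap removing the acidic alkyne proton.

Step 2
Reactants: 4 2,2-dimethyl-7-(trimethylsilyl)hept-6-ynenitrile
Product: 6 2,2-dimethyl-7-(trimethylsilyl)hept-6-ynal, via N-alumanyl imine 5 (not isolated)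
Conditions: DIBAL-H, toluene, −78 °C to 0 °C; then aq. Rochelle salt, SiO2
Reagents that add atoms: water, O
Why: Partial reduction of a nitrile by DIBAL-H stops at the aluminium imine, which hydrolyses on work-up to the non-enolisable α-quaternary aldehyde.

Step 3
Reactants: 6 2,2-dimethyl-7-(trimethylsilyl)hept-6-ynal
Product: 7 [(7E)-8-iodo-6,6-dimethyloct-7-en-1-yn-1-yl]trimethylsilane
Conditions: CrCl2, CHI3, THF/dioxane, 0 °C to rt
Reagents that add atoms: iodoform, IC(I)I
Why: Takai olefination through a gem-dichromium carbenoid gives the (E)-iodoalkene (the future C5=C6 bond), E selectivity being highest for hindered aldehydes of this kind.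

Step 4
Reactants: 7 [(7E)-8-iodo-6,6-dimethyloct-7-en-1-yn-1-yl]trimethylsilane; 8 (E)-prop-1-en-1-ylboronic acid
Product: 10 (7E,9E)-6,6-dimethylundeca-7,9-dien-1-yne, via TMS-dienyne 9 (not isolated)
Conditions: Pd(dppf)Cl2 (cat.), aq. K2CO3, THF, 50 °C; then MeOH, rt
Reagents that add atoms: none
Why: Suzuki–Miyaura coupling joins the two alkenyl partners with retention of both geometries to give the (E,E)-diene C5–C8, and the carbonate in methanol then removes the alkynyl silyl group in the same flask.

Step 5
Reactants: 10 (7E,9E)-6,6-dimethylundeca-7,9-dien-1-yne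
Product: 12 (2E,8E,10E)-3,7,7-trimethyldodeca-2,8,10-trien-1-ol, via alkenylalane 11 (not isolated)
Conditions: AlMe3, Cp2ZrCl2 (cat.), CH2Cl2, 0 °C to rt; then n-BuLi, THF, −78 °C; (CH2O)n, rt
Reagents that add atoms: trimethylaluminium, C[Al](C)C; formaldehyde (as paraformaldehyde), C=O
Why: Negishi zirconium-catalysed carboalumination adds methyl and aluminium syn across the terminal alkyne, and the alkenyl aluminate is hydroxymethylated with retention to give the (E)-3-methyl allylic alcohol; the internal conjugated diene should not be carbometalated under these conditions.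

Step 6
Reactants: 12 (2E,8E,10E)-3,7,7-trimethyldodeca-2,8,10-trien-1-ol
Product: 13 {(2S,3S)-3-[(5E,7E)-4,4-dimethylnona-5,7-dien-1-yl]-3-methyloxiran-2-yl}methanol
Conditions: Ti(OiPr)4 (cat.), L-(+)-diethyl tartrate (cat.), t-BuOOH, 4 Å MS, CH2Cl2, −20 °C
Reagents that add atoms: tert-butyl hydroperoxide, CC(C)(C)OO
Why: Sharpless asymmetric epoxidation is directed by the allylic hydroxyl, so the diene is left alone, and L-(+)-tartrate gives the (2S,3S) epoxide of an (E)-3-methyl-2-alken-1-ol, whose C3 becomes C10.

Step 7
Reactants: 13 {(2S,3S)-3-[(5E,7E)-4,4-dimethylnona-5,7-dien-1-yl]-3-methyloxiran-2-yl}methanol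
Product: 14 (2R,3S)-2-(chloromethyl)-3-[(5E,7E)-4,4-dimethylnona-5,7-dien-1-yl]-3-methyloxirane
Conditions: PPh3, CCl4, NaHCO3, reflux
Reagents that add atoms: carbon tetrachloride, ClC(Cl)(Cl)Cl
Why: Appel chlorination replaces the primary hydroxyl under buffered, non-acidic conditions that leave the epoxide and its two stereocentres untouched (the C2 descriptor changes only through the priority rules).

Step 8
Reactants: 14 (2R,3S)-2-(chloromethyl)-3-[(5E,7E)-4,4-dimethylnona-5,7-dien-1-yl]-3-methyloxirane
Product: 16 (3S,8E,10E)-3,7,7-trimethyldodeca-8,10-dien-1-yn-3-ol, via chlorovinyl carbinolate 15 (not isolated)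
Conditions: LDA (excess), THF, −40 °C to −20 °C; then aq. NH4Cl
Reagents that add atoms: none
Why: Base-induced fragmentation of a 2,3-epoxy chloride (deprotonation next to Cl opens the epoxide, then loss of HCl) gives the terminal propargylic alcohol; the C3–O bond is never broken, so the tertiary carbinol C10 keeps the S configuration.

Step 9
Reactants: 17 5-iodovanillin (4-hydroxy-3-iodo-5-methoxybenzaldehyde)
Product: 19 2-iodo-6-methoxybenzene-1,4-diol, via aryl formate 18 (not isolated)
Conditions: H2O2 (aq.), NaOH, THF/H2O, 0 °C to rt, N2; then aq. HCl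
Reagents that add atoms: hydrogen peroxide, OO
Why: Dakin oxidation of a para-hydroxybenzaldehyde (aryl migration in the peroxide adduct, then hydrolysis of the formate) replaces CHO by OH and gives the hydroquinone with iodine and methoxy in the required positions.

Step 10
Reactants: 19 2-iodo-6-methoxybenzene-1,4-diol
Product: 20 2-iodo-6-methoxy-1,4-phenylene diacetate
Conditions: Ac2O, pyridine, DMAP (cat.), CH2Cl2, rt
Reagents that add atoms: acetic anhydride, CC(=O)OC(C)=O
Why: Acylation of both phenols protects the air-sensitive hydroquinone and makes the ring electron-poor, which later slows ionisation of the chloroallene.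

Step 11
Reactants: 16 (3S,8E,10E)-3,7,7-trimethyldodeca-8,10-dien-1-yn-3-ol; 20 2-iodo-6-methoxy-1,4-phenylene diacetate
Product: 21 2-[(3S,8E,10E)-3-hydroxy-3,7,7-trimethyldodeca-8,10-dien-1-yn-1-yl]-6-methoxy-1,4-phenylene diacetate
Conditions: Pd(PPh3)2Cl2 (cat.), CuI (cat.), Et3N, THF, rt, degassed
Reagents that add atoms: none
Why: Sonogashira coupling of an aryl iodide with a tertiary propargylic alcohol runs at room temperature with a tertiary amine, so the aryl acetates should stay on and the ortho oxygen cannot cyclise onto the alkyne.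

Step 12
Reactants: 21 2-[(3S,8E,10E)-3-hydroxy-3,7,7-trimethyldodeca-8,10-dien-1-yn-1-yl]-6-methoxy-1,4-phenylene diacetate
Product: 23 2-[(8E,10E)-1-chloro-3,7,7-trimethyldodeca-1,2,8,10-tetraen-1-yl]-6-methoxy-1,4-phenylene diacetate with (aR) allene axis, via propargylic mesylate 22 (not isolated)
Conditions: MsCl, Et3N, THF, −78 °C to −40 °C; then LiCuCl2 (from CuCl and LiCl), THF, −78 °C to −20 °C; cold work-up, short filtration through Et3N-deactivated SiO2, used at once
Reagents that add atoms: lithium dichlorocuprate LiCuCl2, [Li+].Cl[Cu-]Cl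
Why: SN2′ substitution of a propargylic sulfonate by a halocuprate delivers chloride to the aryl-bearing alkyne carbon C11 anti to the mesylate leaving from C10, so the (S)-carbinol should be translated into the (aR) axis; low temperature and short contact are meant to prevent ionisation of the tertiary mesylate and cuprate-induced racemisation.

Step 13
Reactants: 23 2-[(8E,10E)-1-chloro-3,7,7-trimethyldodeca-1,2,8,10-tetraen-1-yl]-6-methoxy-1,4-phenylene diacetate with (aR) allene axis
Product: 24 2-{(E)-chloro[(2S,4aS,8aS)-2,5,5,8a-tetramethyl-4a,5,6,7,8,8a-hexahydronaphthalen-1(2H)-ylidene]methyl}-6-methoxy-1,4-phenylene diacetate (the 6,7-didehydro target diacetate)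
Conditions: toluene (0.01 M, degassed), BHT (cat.), 2,6-di-tert-butyl-4-methylpyridine (0.2 equiv), silylated sealed tube, 140–160 °C
Reagents that add atoms: none
Why: Proposed new method: a thermal, concerted but asynchronous intramolecular Diels–Alder reaction in which the (5E,7E)-diene adds suprafacially across the C9=C10 π bond of the chloroallene (C8–C9 bond to the sp carbon leading, C5–C10 following) while C9=C11 stays behind as the exocyclic chloro(aryl)alkene; the closest known reaction type is the thermal intramolecular Diels–Alder reaction of allenes with axial-to-central chirality transfer, which has not been shown with a 1-aryl-1-chloroallene as dienophile. Ring B closes as the six-membered ring of the [4+2] itself and ring A closes in the same event as the six-membered ring holding the four-carbon tether C1–C4 (1,3,9-decatriene mode giving the fused bicyclo[4.4.0] system), the C4 gem-dimethyl group favouring the folded conformer. The π lobes of C9=C10 lie in the plane of the C11 substituents, so the diene must approach over Cl or over the aryl ring; approach over the smaller Cl, anti to the aryl ring, puts Cl cis to C8 (E alkene) and, with the (aR) axis, fixes C10 as S. C5 follows from the anti, chair-like tether transition state (C10 methyl under the diene, tether outside), which gives the trans ring fusion, and C8 follows from the (E,E)-diene, whose inside hydrogens H5 and H8 end cis (8β-methyl). The selectivities needed are therefore attack on the Cl face, secured by the aryl ring, trans over cis fusion, which is the least secured, and reaction at C9=C10 instead of C9=C11, secured by the tether length (six- against seven-membered ring). The electron-poor diacetoxyaryl group, the apolar solvent and the hindered pyridine as HCl trap should hold back ionisation of the C–Cl bond, which would racemise the axis.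

Step 14
Reactants: 24 the 6,7-didehydro target diacetate
Product: 25 2-{(E)-chloro[(2S,4aS,8aS)-2,5,5,8a-tetramethyloctahydronaphthalen-1(2H)-ylidene]methyl}-6-methoxy-1,4-phenylene diacetate
Conditions: 2-nitrobenzenesulfonylhydrazide (excess, in portions), Et3N, CH2Cl2, rt
Reagents that add atoms: none
Why: Diimide transfers H2 through a cyclic transition state to the cis-disubstituted C6=C7 bond and leaves the tetrasubstituted chloroalkene and its C–Cl bond alone, where metal hydrogenation could cleave it; no stereocentre is touched.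

Step 15
Reactants: 25 2-{(E)-chloro[(2S,4aS,8aS)-2,5,5,8a-tetramethyloctahydronaphthalen-1(2H)-ylidene]methyl}-6-methoxy-1,4-phenylene diacetate
Product: 26 2-{(E)-chloro[(2S,4aS,8aS)-2,5,5,8a-tetramethyloctahydronaphthalen-1(2H)-ylidene]methyl}-6-methoxybenzene-1,4-diol (CNP0162917.1)
Conditions: K2CO3, MeOH (degassed), argon, 0 °C to rt; then degassed aq. NH4Cl
Reagents that add atoms: none
Why: Base-catalysed transesterification removes both aryl acetates without touching the vinyl chloride, and oxygen is excluded because the free hydroquinone would otherwise be oxidised to the quinone.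

**Compound list**

1 | isobutyronitrile | CC(C)C#N | starting material
2 | (5-chloropent-1-yn-1-yl)trimethylsilane | C[Si](C)(C)C#CCCCCl | starting material
3 | lithiated isobutyronitrile | [Li+].CC(C)=C=[N-] | intermediate (not isolated)
4 | 2,2-dimethyl-7-(trimethylsilyl)hept-6-ynenitrile | N#CC(C)(C)CCCC#C[Si](C)(C)C | intermediate
5 | N-(diisobutylalumanyl) imine of aldehyde 6 | CC(C)C[Al](CC(C)C)N=CC(C)(C)CCCC#C[Si](C)(C)C | intermediate (not isolated)
6 | 2,2-dimethyl-7-(trimethylsilyl)hept-6-ynal | O=CC(C)(C)CCCC#C[Si](C)(C)C | intermediate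
7 | [(7E)-8-iodo-6,6-dimethyloct-7-en-1-yn-1-yl]trimethylsilane | I/C=C/C(C)(C)CCCC#C[Si](C)(C)C | intermediate
8 | (E)-prop-1-en-1-ylboronic acid | C/C=C/B(O)O | starting material
9 | [(7E,9E)-6,6-dimethylundeca-7,9-dien-1-yn-1-yl]trimethylsilane | C/C=C/C=C/C(C)(C)CCCC#C[Si](C)(C)C | intermediate (not isolated)
10 | (7E,9E)-6,6-dimethylundeca-7,9-dien-1-yne | C/C=C/C=C/C(C)(C)CCCC#C | intermediate
11 | dimethyl[(1E,7E,9E)-2,6,6-trimethylundeca-1,7,9-trien-1-yl]alumane | C/C=C/C=C/C(C)(C)CCC/C(C)=C/[Al](C)C | intermediate (not isolated)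
12 | (2E,8E,10E)-3,7,7-trimethyldodeca-2,8,10-trien-1-ol | C/C=C/C=C/C(C)(C)CCC/C(C)=C/CO | intermediate
13 | {(2S,3S)-3-[(5E,7E)-4,4-dimethylnona-5,7-dien-1-yl]-3-methyloxiran-2-yl}methanol | OC[C@@H]1O[C@@]1(C)CCCC(C)(C)/C=C/C=C/C | intermediate
14 | (2R,3S)-2-(chloromethyl)-3-[(5E,7E)-4,4-dimethylnona-5,7-dien-1-yl]-3-methyloxirane | ClC[C@@H]1O[C@@]1(C)CCCC(C)(C)/C=C/C=C/C | intermediate
15 | lithium (3S,8E,10E)-1-chloro-3,7,7-trimethyldodeca-1,8,10-trien-3-olate (C1=C2 geometry not defined) | [Li+].[O-][C@](C)(C=CCl)CCCC(C)(C)/C=C/C=C/C | intermediate (not isolated)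
16 | (3S,8E,10E)-3,7,7-trimethyldodeca-8,10-dien-1-yn-3-ol | C#C[C@@](C)(O)CCCC(C)(C)/C=C/C=C/C | intermediate
17 | 5-iodovanillin (4-hydroxy-3-iodo-5-methoxybenzaldehyde) | COc1cc(C=O)cc(I)c1O | starting material
18 | 4-hydroxy-3-iodo-5-methoxyphenyl formate | COc1cc(OC=O)cc(I)c1O | intermediate (not isolated)
19 | 2-iodo-6-methoxybenzene-1,4-diol | COc1cc(O)cc(I)c1O | intermediate
20 | 2-iodo-6-methoxy-1,4-phenylene diacetate | COc1cc(OC(C)=O)cc(I)c1OC(C)=O | intermediate
21 | 2-[(3S,8E,10E)-3-hydroxy-3,7,7-trimethyldodeca-8,10-dien-1-yn-1-yl]-6-methoxy-1,4-phenylene diacetate | C/C=C/C=C/C(C)(C)CCC[C@](C)(O)C#Cc1cc(OC(C)=O)cc(OC)c1OC(C)=O | intermediate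
22 | methanesulfonate of 21 (S at the carbinol carbon) | C/C=C/C=C/C(C)(C)CCC[C@](C)(OS(C)(=O)=O)C#Cc1cc(OC(C)=O)cc(OC)c1OC(C)=O | intermediate (not isolated)
23 | 2-[(8E,10E)-1-chloro-3,7,7-trimethyldodeca-1,2,8,10-tetraen-1-yl]-6-methoxy-1,4-phenylene diacetate, (aR) allene axis | C/C=C/C=C/C(C)(C)CCCC(C)=[C@@]=C(Cl)c1cc(OC(C)=O)cc(OC)c1OC(C)=O | intermediate (key-step precursor)
24 | 2-{(E)-chloro[(2S,4aS,8aS)-2,5,5,8a-tetramethyl-4a,5,6,7,8,8a-hexahydronaphthalen-1(2H)-ylidene]methyl}-6-methoxy-1,4-phenylene diacetate | COc1cc(OC(C)=O)cc(/C(Cl)=C2/[C@@H](C)C=C[C@H]3C(C)(C)CCC[C@]23C)c1OC(C)=O | intermediate (key-step product)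
25 | 2-{(E)-chloro[(2S,4aS,8aS)-2,5,5,8a-tetramethyloctahydronaphthalen-1(2H)-ylidene]methyl}-6-methoxy-1,4-phenylene diacetate | COc1cc(OC(C)=O)cc(/C(Cl)=C2/[C@@H](C)CC[C@H]3C(C)(C)CCC[C@]23C)c1OC(C)=O | intermediate
26 | 2-{(E)-chloro[(2S,4aS,8aS)-2,5,5,8a-tetramethyloctahydronaphthalen-1(2H)-ylidene]methyl}-6-methoxybenzene-1,4-diol | COc1cc(O)cc(/C(Cl)=C2/[C@@H](C)CC[C@H]3C(C)(C)CCC[C@]23C)c1O | target

**Step count**

Total: 15 steps. Longest linear sequence: 13 steps (steps 1–8 and 11–15); the aryl branch is steps 9–10.

**Steps most likely to fail**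

1. Step 13 (proposed new method). The cycloaddition may be slower than ionisation of the C–Cl bond, which would racemise the axis or isomerise the allene to the propargylic chloride. The allene may also dimerise by [2+2], or the reaction may pass through the syn (cis-fused) transition state.
Fallback with known chemistry, setting out from allylic alcohol 12 and returning at 24: MnO2 oxidation of 12 gives (2E,8E,10E)-3,7,7-trimethyldodeca-2,8,10-trienal F1. This activated enal is cyclised in a Lewis-acid-catalysed, enantioselective type 1 intramolecular Diels–Alder reaction (protonated diphenylprolinol-derived B-aryl oxazaborolidine with HNTf2, CH2Cl2, low temperature). The endo transition state, with the formyl group and the C10 methyl under the diene, should give the trans-fused (1S,2S,4aS,8aS)-2,5,5,8a-tetramethyl-1,2,4a,5,6,7,8,8a-octahydronaphthalene-1-carbaldehyde F2. Nozaki–Hiyama–Kishi coupling of F2 with aryl iodide 20 (CrCl2, NiCl2 cat., DMF) gives the C11 carbinol F3 as an epimer mixture. Dess–Martin periodinane oxidises F3 to the aryl ketone F4. Conversion of the ketone into the chloroalkene with (PhO)3P/Cl2/Et3N then gives 24, where the route is rejoined before the diimide step. In this variant the C9=C11 geometry is set in the elimination and not by a cycloaddition, so the E isomer may have to be separated from the Z isomer.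

2. Step 12. The tertiary propargylic mesylate may ionise before the cuprate attacks, the chlorocuprate may racemise the chloroallene, or direct substitution at C10 may compete. Each of these erodes or destroys the axial chirality.
Fallback, setting out from 12 and returning at 23: chloride is delivered syn from a chlorosulfite (SNi′) instead of anti from a cuprate, which requires the enantiomeric carbinol. Epoxidation of 12 with D-(−)-diethyl tartrate gives the (2R,3R)-epoxy alcohol F5. Appel chlorination gives the epoxy chloride F6, LDA fragmentation gives the (R)-alkynol F7, and Sonogashira coupling with 20 gives the (R)-aryl alkynol F8. SOCl2 in Et2O/dioxane at 0 °C without amine base forms the chlorosulfite F9, which loses SO2 and passes Cl to C11 on the face the oxygen leaves, giving the same (aR)-chloroallene 23.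

3. Step 14. The ring alkene C6=C7 is shielded by C4, C5 and the C8 methyl, so the reduction may stall, and long exposure to the basic medium may strip the acetates early.
Fallback, setting out from 24 and returning at 25: homogeneous catalytic hydrogenation with RhCl(PPh3)3 and H2 in benzene/EtOH. This catalyst discriminates by alkene coordination, reduces disubstituted alkenes, does not bind tetrasubstituted ones and does not normally cleave vinyl C–Cl bonds. No new compound is made.

**Further compounds**

F1 | step 13 | (2E,8E,10E)-3,7,7-trimethyldodeca-2,8,10-trienal | C/C=C/C=C/C(C)(C)CCC/C(C)=C/C=O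
F2 | step 13 | (1S,2S,4aS,8aS)-2,5,5,8a-tetramethyl-1,2,4a,5,6,7,8,8a-octahydronaphthalene-1-carbaldehyde | O=C[C@H]2[C@@H](C)C=C[C@H]3C(C)(C)CCC[C@]23C
F3 | step 13 | 2-{hydroxy[(1S,2S,4aS,8aS)-2,5,5,8a-tetramethyl-1,2,4a,5,6,7,8,8a-octahydronaphthalen-1-yl]methyl}-6-methoxy-1,4-phenylene diacetate (carbinol epimers) | COc1cc(OC(C)=O)cc(C(O)[C@H]2[C@@H](C)C=C[C@H]3C(C)(C)CCC[C@]23C)c1OC(C)=O
F4 | step 13 | 2-methoxy-6-{[(1S,2S,4aS,8aS)-2,5,5,8a-tetramethyl-1,2,4a,5,6,7,8,8a-octahydronaphthalen-1-yl]carbonyl}-1,4-phenylene diacetate | COc1cc(OC(C)=O)cc(C(=O)[C@H]2[C@@H](C)C=C[C@H]3C(C)(C)CCC[C@]23C)c1OC(C)=O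
F5 | step 12 | {(2R,3R)-3-[(5E,7E)-4,4-dimethylnona-5,7-dien-1-yl]-3-methyloxiran-2-yl}methanol | OC[C@H]1O[C@]1(C)CCCC(C)(C)/C=C/C=C/C
F6 | step 12 | (2S,3R)-2-(chloromethyl)-3-[(5E,7E)-4,4-dimethylnona-5,7-dien-1-yl]-3-methyloxirane | ClC[C@H]1O[C@]1(C)CCCC(C)(C)/C=C/C=C/C
F7 | step 12 | (3R,8E,10E)-3,7,7-trimethyldodeca-8,10-dien-1-yn-3-ol | C#C[C@](C)(O)CCCC(C)(C)/C=C/C=C/C
F8 | step 12 | 2-[(3R,8E,10E)-3-hydroxy-3,7,7-trimethyldodeca-8,10-dien-1-yn-1-yl]-6-methoxy-1,4-phenylene diacetate | C/C=C/C=C/C(C)(C)CCC[C@@](C)(O)C#Cc1cc(OC(C)=O)cc(OC)c1OC(C)=O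
F9 | step 12 | chlorosulfite of F8 (R at the carbinol carbon) | C/C=C/C=C/C(C)(C)CCC[C@@](C)(OS(Cl)=O)C#Cc1cc(OC(C)=O)cc(OC)c1OC(C)=O
F0 | step 14 | none | none
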